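**Plan**
1. Retrosynthesis: the O8–acyl bond and the C6–H bond are removed together (Evans–Tishchenko retron: the 1,3-anti 6-OH/8-O-acyl pair across C7), giving ring β-hydroxy enone 23 and aldehyde 25. The ring is then cut at C5–C6 (alkenyl iodide + aldehyde), and the chain at C7–C8 (aldol) and C1–C2 (sp2–sp3 coupling).
2. Enabling feature: in the ten-membered carbocycle the oxygenated C6 sits directly on sp2 C5 of the (E)-C4=C5 trisubstituted alkene. In the open chain both atoms are electrophiles (C5–I, C6=O), and Cr(II)/Ni reverses the polarity of C5.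
3. Forward order: the C8→C5 chain is built by two alkyne carboalumination/iodination cycles around one Negishi coupling, and the C6–C7 unit is added by aldol. The only carbocycle is closed last (step 11); C6 is then oxidised, O8 unmasked, and the ester and C6–H installed in one step.
4. Stereochemistry: C7 and C8 come from (R)-4-benzyloxazolidinone (Evans syn aldol). C6 comes from intramolecular hydride delivery, 1,3-anti to O8. Both ring (E)-alkenes come from syn-carboalumination and are retained in the couplings.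

Key step: step 11

Remark: ring positions follow germacrane numbering: C1=C10(Me), C2, C3, C4(Me)=C5, C6 (OH), C7 (iPr), C8 (O-acyl), C9. Compounds 1, 4, 11, 12 and 24 are taken as catalogue materials.

**Step 1**
Reactants: 1 tert-butyl(but-3-yn-1-yloxy)dimethylsilane
Product: 3 tert-butyl{[(3E)-4-iodo-3-methylbut-3-en-1-yl]oxy}dimethylsilane, via alkenyldimethylalane 2 (not isolated)
Conditions: AlMe3 (2.5 equiv), Cp2ZrCl2 (0.25 equiv), CH2Cl2, 0 °C to rt; then I2, THF, −30 to 0 °C
Reagents that add atoms: trimethylaluminium C[Al](C)C; iodine II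
Why: Zirconium-catalysed methylalumination of a terminal alkyne (Negishi carboalumination) is a syn addition that puts CH3 on the internal and aluminium on the terminal carbon, and iodinolysis of the C–Al bond of 2 goes with retention, so the (E)-alkenyl iodide (future C1=C10 alkene) is set here.

**Step 2**
Reactants: 3 tert-butyl{[(3E)-4-iodo-3-methylbut-3-en-1-yl]oxy}dimethylsilane; 4 (4-bromobut-1-yn-1-yl)trimethylsilane
Product: 6 tert-butyldimethyl{[(3E)-3-methyl-8-(trimethylsilyl)oct-3-en-7-yn-1-yl]oxy}silane, via alkylzinc bromide 5 (not isolated)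
Conditions: 4, Zn dust (cat. BrCH2CH2Br/TMSCl), LiCl, THF, 50 °C; then 3, PdCl2(dppf) (3 mol %), THF, rt to 40 °C
Reagents that add atoms: none
Why: Negishi sp3–sp2 cross-coupling: zinc insertion into the primary bromide gives 5, which couples with the alkenyl iodide under Pd/dppf with retention of the (E)-geometry, while the C-silyl group keeps the alkyne terminus inert.

**Step 3**
Reactants: 6 tert-butyldimethyl{[(3E)-3-methyl-8-(trimethylsilyl)oct-3-en-7-yn-1-yl]oxy}silane
Product: 7 (3E)-3-methyloct-3-en-7-yn-1-ol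
Conditions: TBAF (2.5 equiv), THF, 0 °C to rt
Reagents that add atoms: none
Why: Fluoride-induced desilylation cleaves the O–Si and the C(sp)–Si bond in one operation and leaves the trisubstituted alkene untouched.

**Step 4**
Reactants: 7 (3E)-3-methyloct-3-en-7-yn-1-ol
Product: 9 (3E,7E)-8-iodo-3,7-dimethylocta-3,7-dien-1-ol, via bis(dimethylaluminium) intermediate 8 (not isolated)
Conditions: AlMe3 (3.5 equiv), Cp2ZrCl2 (0.3 equiv), CH2Cl2, 0 °C to rt; then I2, THF, −30 °C; aq. Rochelle salt
Reagents that add atoms: trimethylaluminium C[Al](C)C; iodine II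
Why: Second Negishi carboalumination/iodinolysis: the hydroxyl is masked in the flask as its dimethylaluminium alkoxide (8), the trisubstituted alkene is inert, and syn addition with retentive iodinolysis sets the (E)-C4=C5 alkenyl iodide.

**Step 5**
Reactants: 9 (3E,7E)-8-iodo-3,7-dimethylocta-3,7-dien-1-ol
Product: 10 (3E,7E)-8-iodo-3,7-dimethylocta-3,7-dienal
Conditions: Dess–Martin periodinane, NaHCO3, CH2Cl2, 0 °C; used at once
Reagents that add atoms: none
Why: Dess–Martin oxidation under bicarbonate buffer is fast and non-basic enough to give the β,γ-unsaturated aldehyde without migration of the C1=C10 alkene into conjugation, provided 10 is used at once.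

**Step 6**
Reactants: 11 (4R)-4-benzyl-1,3-oxazolidin-2-one; 12 3-methylbutanoyl chloride
Product: 14 (4R)-4-benzyl-3-(3-methylbutanoyl)-1,3-oxazolidin-2-one, via lithium oxazolidinide 13 (not isolated)
Conditions: n-BuLi, THF, −78 °C; then 12, −78 to 0 °C
Reagents that add atoms: none
Why: N-Acylation of the lithiated oxazolidinone with an acid chloride is the standard entry to Evans imides.

**Step 7**
Reactants: 14 (4R)-4-benzyl-3-(3-methylbutanoyl)-1,3-oxazolidin-2-one; 10 (3E,7E)-8-iodo-3,7-dimethylocta-3,7-dienal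
Product: 16 (4R)-4-benzyl-3-[(2R,3S,5E,9E)-3-hydroxy-10-iodo-5,9-dimethyl-2-(propan-2-yl)deca-5,9-dienoyl]-1,3-oxazolidin-2-one, via dibutylboron Z-enolate 15 (not isolated)
Conditions: Bu2BOTf, iPr2NEt, CH2Cl2, −78 to 0 °C; then 10, −78 to 0 °C; pH 7 buffer, MeOH, H2O2, 0 °C
Reagents that add atoms: none
Why: Evans syn-aldol reaction: the (Z)-boron enolate 15 reacts through a closed Zimmerman–Traxler chair on the enolate face opposite the benzyl group of the (R)-auxiliary, which sets C7 and C8 (2R,3S in 16, the iPr/O relationship of the target) in one step.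

**Step 8**
Reactants: 16 (4R)-4-benzyl-3-[(2R,3S,5E,9E)-3-hydroxy-10-iodo-5,9-dimethyl-2-(propan-2-yl)deca-5,9-dienoyl]-1,3-oxazolidin-2-one
Product: 17 (2R,3S,5E,9E)-3-hydroxy-10-iodo-N-methoxy-N,5,9-trimethyl-2-(propan-2-yl)deca-5,9-dienamide
Conditions: MeNH(OMe)·HCl, AlMe3, THF, −20 to 0 °C
Reagents that add atoms: N,O-dimethylhydroxylamine hydrochloride CNOC.Cl
Why: Weinreb transamidation with the aluminium amide of N,O-dimethylhydroxylamine, assisted by the free β-hydroxyl, removes the auxiliary from the hindered α-isopropyl imide without touching C7 or C8.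

**Step 9**
Reactants: 17 (2R,3S,5E,9E)-3-hydroxy-10-iodo-N-methoxy-N,5,9-trimethyl-2-(propan-2-yl)deca-5,9-dienamide
Product: 18 (2R,3S,5E,9E)-10-iodo-N-methoxy-N,5,9-trimethyl-2-(propan-2-yl)-3-(triethylsilyloxy)deca-5,9-dienamide
Conditions: TESOTf, 2,6-lutidine, CH2Cl2, −78 to 0 °C
Reagents that add atoms: triethylsilyl trifluoromethanesulfonate CC[Si](CC)(CC)OS(=O)(=O)C(F)(F)F
Why: Silylation with a silyl triflate and a hindered pyridine base protects the hindered secondary C8 hydroxyl as a triethylsilyl ether that can later be removed under near-neutral conditions.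

**Step 10**
Reactants: 18 (2R,3S,5E,9E)-10-iodo-N-methoxy-N,5,9-trimethyl-2-(propan-2-yl)-3-(triethylsilyloxy)deca-5,9-dienamide
Product: 19 (2R,3S,5E,9E)-10-iodo-5,9-dimethyl-2-(propan-2-yl)-3-(triethylsilyloxy)deca-5,9-dienal
Conditions: DIBAL-H, THF, −78 °C; aq. Rochelle salt
Reagents that add atoms: none
Why: DIBAL-H reduction of a Weinreb amide stops at the aldehyde because the chelated tetrahedral aluminium intermediate survives until work-up, and at −78 °C the C7 stereocentre is not enolised.

**Step 11**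
Reactants: 19 (2R,3S,5E,9E)-10-iodo-5,9-dimethyl-2-(propan-2-yl)-3-(triethylsilyloxy)deca-5,9-dienal
Product: 21 (2E,6E,9S,10S)-3,7-dimethyl-10-(propan-2-yl)-9-(triethylsilyloxy)cyclodeca-2,6-dien-1-ol as both C1 epimers, via alkenylchromium(III) dichloride 20 (not isolated)
Conditions: CrCl2 (10 equiv), NiCl2 (0.1 equiv), degassed DMSO/THF, rt, dark; 19 added by syringe pump to 2 mM
Reagents that add atoms: none
Why: Nozaki–Hiyama–Kishi reaction used as a macrocyclisation: Ni(0) formed in situ inserts into the C5–I bond with retention of the (E)-geometry, transmetalation to Cr(III) gives alkenylchromium 20, and this non-basic nucleophile adds to the C6 aldehyde, so that two electrophilic carbons are joined by reductive polarity reversal. The closest known reaction type is the intramolecular Cr/Ni alkenyl iodide–aldehyde coupling that closes nine- to eleven-membered carbocycles and lactones. The ten-membered ring closes in a 10-exo-trig mode by attack of C5 on the C6 carbonyl, which leaves C4=C5 endocyclic and (E) because its geometry was fixed in the chain, as was that of C1=C10. The only new stereocentre is C6, controlled by the adjacent C7 centre (Felkin–Anh attack anti to the isopropyl group, reinforced by the 1,3-anti preference of the C8 silyloxy group, predicts 6S), but either epimer is acceptable because C6 is oxidised in step 12 and reset in step 15. The step therefore needs chemoselectivity and ring closure over oligomerisation, not facial selectivity: alkenylchromium reagents attack aldehydes only and do not enolise the epimerisable C7–H or touch the silyl ether, and slow addition to high dilution, together with the two (E)-trisubstituted alkenes and the vicinal iPr/OSiEt3 substituents that restrict the chain, favours the intramolecular pathway.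

**Step 12**
Reactants: 21 (2E,6E,9S,10S)-3,7-dimethyl-10-(propan-2-yl)-9-(triethylsilyloxy)cyclodeca-2,6-dien-1-ol (both C1 epimers)
Product: 22 (2E,6E,9S,10R)-3,7-dimethyl-10-(propan-2-yl)-9-(triethylsilyloxy)cyclodeca-2,6-dien-1-one
Conditions: Dess–Martin periodinane, NaHCO3, CH2Cl2, 0 °C to rt, dark
Reagents that add atoms: none
Why: Dess–Martin oxidation of the allylic alcohol converges both C6 epimers on one (E)-enone, so the facial selectivity of step 11 is of no consequence, and buffered conditions at or below rt avoid C7 epimerisation and Cope rearrangement of the 1,5-diene.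

**Step 13**
Reactants: 22 (2E,6E,9S,10R)-3,7-dimethyl-10-(propan-2-yl)-9-(triethylsilyloxy)cyclodeca-2,6-dien-1-one
Product: 23 (2E,6E,9S,10R)-9-hydroxy-3,7-dimethyl-10-(propan-2-yl)cyclodeca-2,6-dien-1-one
Conditions: HF·pyridine, pyridine, THF, 0 °C
Reagents that add atoms: none
Why: Pyridine-buffered HF·pyridine removes the triethylsilyl ether by Si–F bond formation under conditions too weakly basic for E1cB loss of the C8 oxygen or retro-aldol opening of the ring.

**Step 14**
Reactants: 24 (2E)-3-(4-hydroxyphenyl)prop-2-enal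
Product: 25 (2E)-3-[4-(tert-butyldimethylsilyloxy)phenyl]prop-2-enal
Conditions: TBSCl, imidazole, DMF, rt
Reagents that add atoms: tert-butyldimethylsilyl chloride CC(C)(C)[Si](C)(C)Cl
Why: Silylation of the phenol (silyl chloride/imidazole) masks the acidic OH that would otherwise quench the samarium catalyst of step 15.

**Step 15**
Reactants: 23 (2E,6E,9S,10R)-9-hydroxy-3,7-dimethyl-10-(propan-2-yl)cyclodeca-2,6-dien-1-one; 25 (2E)-3-[4-(tert-butyldimethylsilyloxy)phenyl]prop-2-enal
Product: 26 (1S,3E,7E,9S,10S)-9-hydroxy-3,7-dimethyl-10-(propan-2-yl)cyclodeca-3,7-dien-1-yl (2E)-3-[4-(tert-butyldimethylsilyloxy)phenyl]prop-2-enoate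
Conditions: SmI2 (0.3 equiv) premixed with 25 (5 equiv), THF, −10 °C; then 23, −10 °C, dark
Reagents that add atoms: none
Why: Evans–Tishchenko reaction: the O8 hemiacetal of aldehyde 25, held together with the C6 carbonyl on samarium(III) (formed from SmI2 and 25), transfers its hydride intramolecularly through a six-membered chair so that the new C6–H is syn to O8 (6S, 1,3-anti), and the oxidised hemiacetal remains as the O8 ester, which differentiates the two oxygens without protecting groups.

**Step 16**
Reactants: 26 (1S,3E,7E,9S,10S)-9-hydroxy-3,7-dimethyl-10-(propan-2-yl)cyclodeca-3,7-dien-1-yl (2E)-3-[4-(tert-butyldimethylsilyloxy)phenyl]prop-2-enoate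
Product: 27 (1S,3E,7E,9S,10S)-9-hydroxy-3,7-dimethyl-10-(propan-2-yl)cyclodeca-3,7-dien-1-yl (2E)-3-(4-hydroxyphenyl)prop-2-enoate
Conditions: TBAF, AcOH, THF, 0 °C
Reagents that add atoms: none
Why: Fluoride cleaves the aryl silyl ether rapidly, and acetic acid buffers the phenoxide and alkoxide so that the ester does not migrate from O8 to O6 and the acid-sensitive 1,5-diene is not exposed to strong acid.

**Compound list**
1 | tert-butyl(but-3-yn-1-yloxy)dimethylsilane | C#CCCO[Si](C)(C)C(C)(C)C | starting material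
2 | [(1E)-4-(tert-butyldimethylsilyloxy)-2-methylbut-1-en-1-yl]dimethylalane | C[Al](C)/C=C(\C)CCO[Si](C)(C)C(C)(C)C | intermediate (not isolated)
3 | tert-butyl{[(3E)-4-iodo-3-methylbut-3-en-1-yl]oxy}dimethylsilane | I/C=C(\C)CCO[Si](C)(C)C(C)(C)C | intermediate
4 | (4-bromobut-1-yn-1-yl)trimethylsilane | C[Si](C)(C)C#CCCBr | starting material
5 | [4-(trimethylsilyl)but-3-yn-1-yl]zinc bromide | C[Si](C)(C)C#CCC[Zn]Br | intermediate (not isolated)
6 | tert-butyldimethyl{[(3E)-3-methyl-8-(trimethylsilyl)oct-3-en-7-yn-1-yl]oxy}silane | C[Si](C)(C)C#CCC/C=C(\C)CCO[Si](C)(C)C(C)(C)C | intermediate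
7 | (3E)-3-methyloct-3-en-7-yn-1-ol | C#CCC/C=C(\C)CCO | intermediate
8 | dimethylaluminium alkoxide of the (1E,5E)-8-hydroxy-2,6-dimethylocta-1,5-dien-1-yl dimethylalane | C[Al](C)/C=C(\C)CC/C=C(\C)CCO[Al](C)C | intermediate (not isolated)
9 | (3E,7E)-8-iodo-3,7-dimethylocta-3,7-dien-1-ol | I/C=C(\C)CC/C=C(\C)CCO | intermediate
10 | (3E,7E)-8-iodo-3,7-dimethylocta-3,7-dienal | I/C=C(\C)CC/C=C(\C)CC=O | intermediate
11 | (4R)-4-benzyl-1,3-oxazolidin-2-one | O=C1N[C@H](Cc2ccccc2)CO1 | starting material
12 | 3-methylbutanoyl chloride | CC(C)CC(Cl)=O | starting material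
13 | lithium (4R)-4-benzyl-2-oxo-1,3-oxazolidin-3-ide | [Li]N1[C@H](Cc2ccccc2)COC1=O | intermediate (not isolated)
14 | (4R)-4-benzyl-3-(3-methylbutanoyl)-1,3-oxazolidin-2-one | CC(C)CC(=O)N1[C@H](Cc2ccccc2)COC1=O | intermediate
15 | (Z)-dibutylboron enolate of 14 | CC(C)/C=C(\OB(CCCC)CCCC)N1[C@H](Cc2ccccc2)COC1=O | intermediate (not isolated)
16 | (4R)-4-benzyl-3-[(2R,3S,5E,9E)-3-hydroxy-10-iodo-5,9-dimethyl-2-(propan-2-yl)deca-5,9-dienoyl]-1,3-oxazolidin-2-one | O=C(N1[C@H](Cc2ccccc2)COC1=O)[C@H](C(C)C)[C@@H](O)C/C(C)=C/CC/C(C)=C/I | intermediate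
17 | (2R,3S,5E,9E)-3-hydroxy-10-iodo-N-methoxy-N,5,9-trimethyl-2-(propan-2-yl)deca-5,9-dienamide | CON(C)C(=O)[C@H](C(C)C)[C@@H](O)C/C(C)=C/CC/C(C)=C/I | intermediate
18 | (2R,3S,5E,9E)-10-iodo-N-methoxy-N,5,9-trimethyl-2-(propan-2-yl)-3-(triethylsilyloxy)deca-5,9-dienamide | CON(C)C(=O)[C@H](C(C)C)[C@@H](O[Si](CC)(CC)CC)C/C(C)=C/CC/C(C)=C/I | intermediate
19 | (2R,3S,5E,9E)-10-iodo-5,9-dimethyl-2-(propan-2-yl)-3-(triethylsilyloxy)deca-5,9-dienal | O=C[C@H](C(C)C)[C@@H](O[Si](CC)(CC)CC)C/C(C)=C/CC/C(C)=C/I | intermediate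
20 | alkenylchromium(III) dichloride derived from 19 | O=C[C@H](C(C)C)[C@@H](O[Si](CC)(CC)CC)C/C(C)=C/CC/C(C)=C/[Cr](Cl)Cl | intermediate (not isolated)
21 | (2E,6E,9S,10S)-3,7-dimethyl-10-(propan-2-yl)-9-(triethylsilyloxy)cyclodeca-2,6-dien-1-ol (both C1 epimers) | C/C1=C\C(O)[C@H](C(C)C)[C@@H](O[Si](CC)(CC)CC)C/C(C)=C/CC1 | intermediate
22 | (2E,6E,9S,10R)-3,7-dimethyl-10-(propan-2-yl)-9-(triethylsilyloxy)cyclodeca-2,6-dien-1-one | C/C1=C\C(=O)[C@H](C(C)C)[C@@H](O[Si](CC)(CC)CC)C/C(C)=C/CC1 | intermediate
23 | (2E,6E,9S,10R)-9-hydroxy-3,7-dimethyl-10-(propan-2-yl)cyclodeca-2,6-dien-1-one | C/C1=C\C(=O)[C@H](C(C)C)[C@@H](O)C/C(C)=C/CC1 | intermediate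
24 | (2E)-3-(4-hydroxyphenyl)prop-2-enal | O=C/C=C/c1ccc(O)cc1 | starting material
25 | (2E)-3-[4-(tert-butyldimethylsilyloxy)phenyl]prop-2-enal | O=C/C=C/c1ccc(O[Si](C)(C)C(C)(C)C)cc1 | intermediate
26 | (1S,3E,7E,9S,10S)-9-hydroxy-3,7-dimethyl-10-(propan-2-yl)cyclodeca-3,7-dien-1-yl (2E)-3-[4-(tert-butyldimethylsilyloxy)phenyl]prop-2-enoate | C/C1=C\[C@H](O)[C@H](C(C)C)[C@@H](OC(=O)/C=C/c2ccc(O[Si](C)(C)C(C)(C)C)cc2)C/C(C)=C/CC1 | intermediate
27 | (1S,3E,7E,9S,10S)-9-hydroxy-3,7-dimethyl-10-(propan-2-yl)cyclodeca-3,7-dien-1-yl (2E)-3-(4-hydroxyphenyl)prop-2-enoate | C/C1=C\[C@H](O)[C@H](C(C)C)[C@@H](OC(=O)/C=C/c2ccc(O)cc2)C/C(C)=C/CC1 | target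

**Step count**
Total: 16 steps. Longest linear sequence: 14 steps (1–5, 7–13, 15, 16).

**Steps most likely to fail**

Step 11. Closure of the strained (E,E)-cyclodecadiene may be slower than intermolecular alkenylchromium addition or proto-deiodination. The fallback sets out from Weinreb amide 18. Iodine–lithium exchange (t-BuLi, 2.1 equiv, Et2O, −78 °C, inverse addition at high dilution, then warming to 0 °C) should give an alkenyllithium that is acylated intramolecularly by the Weinreb amide; the chelated tetrahedral intermediate prevents over-addition. This should deliver the enone directly and rejoins the route at 22, bypassing steps 10–12. No new compound is made (entry F0).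

Step 15. The conjugated aldehyde may be diverted by samarium-induced pinacol or Tishchenko dimerisation, or may form the hemiacetal too slowly. The samarium alkoxide may also promote migration of the new ester from O8 to O6 or retro-aldol opening of the ring. The fallback sets out from 23 and installs the coumarate by classical acylation instead of by hydride transfer. Evans–Tishchenko reduction with acetaldehyde (SmI2 cat., THF, −10 °C) should give the 1,3-anti hydroxy acetate F1. Silylation of O6 (TESOTf, 2,6-lutidine) gives silyl ether F2, and DIBAL-H at −78 °C removes the acetate to give alcohol F3. Pinnick oxidation of 25 (NaClO2, NaH2PO4, 2-methylbut-2-ene, t-BuOH/H2O) gives acid F4. Yamaguchi esterification of F3 with F4 (2,4,6-trichlorobenzoyl chloride, Et3N, DMAP, toluene, rt) gives ester F5. TBAF/AcOH then removes both silyl groups and the route is rejoined at 27.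

Step 13. Desilylation of the β-silyloxy enone may be accompanied by E1cB loss of the C8 oxygen through the C6 carbonyl or by epimerisation at C7. The fallback sets out from 21 and changes the order of events. The silyl ether is removed first (PPTS, MeOH, 0 °C) to give diol F6 as both C6 epimers. MnO2 (CH2Cl2, rt, dark) then oxidises only the allylic C6 hydroxyl, so the β-oxygenated enone never meets fluoride, and the route is rejoined at 23.

**Further compounds**
F0 | step 11 | none | none
F1 | step 15 | (1S,3E,7E,9S,10S)-9-hydroxy-3,7-dimethyl-10-(propan-2-yl)cyclodeca-3,7-dien-1-yl acetate | C/C1=C\[C@H](O)[C@H](C(C)C)[C@@H](OC(C)=O)C/C(C)=C/CC1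
F2 | step 15 | (1S,3E,7E,9S,10R)-3,7-dimethyl-10-(propan-2-yl)-9-(triethylsilyloxy)cyclodeca-3,7-dien-1-yl acetate | C/C1=C\[C@H](O[Si](CC)(CC)CC)[C@H](C(C)C)[C@@H](OC(C)=O)C/C(C)=C/CC1
F3 | step 15 | (1S,3E,7E,9S,10R)-3,7-dimethyl-10-(propan-2-yl)-9-(triethylsilyloxy)cyclodeca-3,7-dien-1-ol | C/C1=C\[C@H](O[Si](CC)(CC)CC)[C@H](C(C)C)[C@@H](O)C/C(C)=C/CC1
F4 | step 15 | (2E)-3-[4-(tert-butyldimethylsilyloxy)phenyl]prop-2-enoic acid | OC(=O)/C=C/c1ccc(O[Si](C)(C)C(C)(C)C)cc1
F5 | step 15 | (1S,3E,7E,9S,10R)-3,7-dimethyl-10-(propan-2-yl)-9-(triethylsilyloxy)cyclodeca-3,7-dien-1-yl (2E)-3-[4-(tert-butyldimethylsilyloxy)phenyl]prop-2-enoate | C/C1=C\[C@H](O[Si](CC)(CC)CC)[C@H](C(C)C)[C@@H](OC(=O)/C=C/c2ccc(O[Si](C)(C)C(C)(C)C)cc2)C/C(C)=C/CC1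
F6 | step 13 | (1S,2R,4E,8E)-5,9-dimethyl-2-(propan-2-yl)cyclodeca-4,8-diene-1,3-diol (both C3 epimers) | C/C1=C\C(O)[C@H](C(C)C)[C@@H](O)C/C(C)=C/CC1
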